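0.0277 M d⁻¹ is what the eta run gains in target once its line runs straight, and the zeta run, charged with about twice as much solid substrate, gains 0.0277 M d⁻¹. We call this gain per litre and day, read on the straight part of the line, the target flow; in these two runs it is zero order in the charge.

| setting | eta | zeta | flask |
|---|---|---|---|
| solid substrate | 0.34 M | 0.75 M | 0.50 M |
| remark | run made earlier | run made earlier |  |
| time |  |  | 3.0 d |

| run | time / d | solid substrate / % | target / % | starting material / % |
|---|---|---|---|---|
| eta | 0.250 | 73.1 | 0.7 | 20.4 |
| eta | 0.500 | 68.9 | 1.6 | 20.4 |
| eta | 1.04 | 62.7 | 5.3 | 20.8 |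
| eta | 2.08 | 54.4 | 14.0 | 20.6 |
| eta | 4.00 | 38.1 | 29.4 | 21.4 |
| zeta | 0.333 | 86.9 | 0.1 | 9.6 |
| zeta | 0.833 | 83.8 | 1.8 | 9.3 |
| zeta | 1.67 | 80.6 | 4.6 | 9.8 |
| zeta | 2.50 | 77.0 | 7.9 | 9.5 |
| zeta | 4.00 | 71.8 | 13.2 | 9.8 |

(each reading ± 0.3 percentage points)

1. at 3.0 d, what has stopped the reaction, if anything has (for what has run out or reacted, a solid counts together with what of it has only dissolved) (it is still moving / forward and back rates have come level / all of the solid substrate has reacted)
2. part of the solid substrate that has turned into other species by 3.0 d (what has only dissolved does not count)
3. amount of target at 3.0 d, in percent of the solid substrate charged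
4. amount of starting material at 3.0 d, in percent of the solid substrate charged

- the numbers in the tables scatter by 0.3 percentage points (one standard deviation)
- at the start none of the solid substrate is in solution
- what has only dissolved of solid substrate counts as not reacted
- a reading or a percentage of target counts all its forms, free or not
- the reaction counts as stopped when no species that holds the solid substrate changes by six tenths of a point or more over the second half of the time
- starting material means what is dissolved; the solid is not counted in it

We build the flask up one process at a time. Dissolving first: late in the runs, eta holds 0.0700 M of starting material and zeta 0.0713 M, so we expect 14.0% of this flask's charge. Next, a store we cannot see: at the last readings the columns fall short of the charge by 0.0377 M in eta and 0.0390 M in zeta, which is 7.55% here.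

Then target, solved at both ends and joined. Early it is near zero, late it follows the flow, and the straight line through eta's reading at 1.04 d meets zero at a lag t_L:

t_L = t − c_Y/flow = 0.389 d

y_Y = flow × (t − t_L)/c = 14.5%

That leaves 64.0% as solid substrate, and target still gains 8.3 percentage points over the second half, so we expect it to be moving.

The forecast says it is still moving, with conversion 22.1% (20.8% to 23.4%), target 14.4% (13.6% to 15.3%) and starting material 14.2% (13.7% to 14.8%), on the grounds that “Target grows at the same rate in both runs”. Our target figure is 14.5%, against its 14.4%.

The flask gives it is still moving: conversion 22.1%, target 14.3%, starting material 14.2%.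

    intermediate A ⇌ intermediate B (K = 0.170, k = 8.27 × 10⁻⁶ s⁻¹)
    starting material ⇌ intermediate B (k = 8.34 × 10⁻⁵ s⁻¹)
    crystals ⇌ target, rate k3*(cs3 - [target]) while solid is left; crystals form when [target] > cs3 (solubility = 12.0 mM, k = 5.81 × 10⁻⁴ s⁻¹)
    starting material ⇌ intermediate A (K = 0.630, k = 1.05 × 10⁻⁵ s⁻¹)
    solid substrate ⇌ starting material, rate k5*(cs5 - [starting material]) while solid is left; crystals form when [starting material] > cs5 (solubility = 0.0720 M, k = 2.95 × 10⁻⁴ s⁻¹)
    intermediate A → target (k = 9.98 × 10⁻⁶ s⁻¹)

The flow gave 14.5% of target for this flask, and target, crystals counted, stands at 14.3%. The solution closes half its gap to saturation with starting material in 0.0272 d, far shorter than the 0.804 d half-time of intermediate A by its forward loss to target alone. In this flask at 3.00 d, 63.7% of solid substrate stands beside 14.2% of starting material, and intermediate A has gone from 6.25% to 6.34% since 1.50 d. For a neighbour flask charged with 0.30 M, the same flow gives 24.1% of target, and that flask holds 23.8%.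

(The readings are simulated with constants of no real substance, noise included.)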